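**Strategy.** The depside is cut at its ester carbonyl. This carbon lies between C1 of ring A (the 2-hydroxy-4-methoxy-6-(2-oxononyl)phenyl ring) and the oxygen on C4 of ring B (the orsellinic acid ring), so it is brought in as carbon monoxide. One palladium-catalysed carbonylation joins an aryl iodide, CO and a phenol, making the ring A C1–C(=O) bond and the C(=O)–O bond to ring B without ever handling the hindered, cyclisation-prone ring A acid. The iodide is a 2-iodo-3,5-dimethoxybenzyl unit whose side-chain ketone is masked as a dioxolane; the phenol is benzyl orsellinate. Ketal hydrolysis, chelation-directed mono-demethylation and hydrogenolysis finish the synthesis.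

Key step: step 6

Remark: the target has no stereocentre, so no configuration has to be set or preserved; heptylmagnesium bromide is taken as the commercial ether solution.

**Step 1**
Reactants: 1 3,5-dimethoxyphenylacetic acid
Product: 3 2-(3,5-dimethoxyphenyl)-N-methoxy-N-methylacetamide, via acyl imidazolide 2 (not isolated)
Conditions: CDI, CH2Cl2, rt; then MeNHOMe·HCl, rt
Reagents that add atoms: N,O-dimethylhydroxylamine hydrochloride, CNOC.Cl
Why: Amide coupling through the acyl imidazolide, which the liberated N,O-dimethylhydroxylamine displaces to give the Weinreb amide; nothing else in the molecule competes.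

**Step 2**
Reactants: 3 2-(3,5-dimethoxyphenyl)-N-methoxy-N-methylacetamide; 4 heptylmagnesium bromide
Product: 5 1-(3,5-dimethoxyphenyl)nonan-2-one
Conditions: THF, −10 → 0 °C; then 1 M HCl, 0 °C
Reagents that add atoms: none
Why: Weinreb ketone synthesis, in which the magnesium-chelated tetrahedral adduct survives until the acidic quench so that over-addition should not occur, while low temperature and a modest excess of Grignard reagent offset enolisation of the arylacetyl unit.

**Step 3**
Reactants: 5 1-(3,5-dimethoxyphenyl)nonan-2-one
Product: 6 2-[(3,5-dimethoxyphenyl)methyl]-2-heptyl-1,3-dioxolane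
Conditions: HOCH2CH2OH, TsOH·H2O (cat.), toluene, reflux, Dean–Stark
Reagents that add atoms: ethylene glycol, OCCO
Why: Acid-catalysed ketalisation driven by azeotropic removal of water should convert the unhindered ketone into the dioxolane, and the aryl methyl ethers are inert.

**Step 4**
Reactants: 6 2-[(3,5-dimethoxyphenyl)methyl]-2-heptyl-1,3-dioxolane
Product: 7 2-heptyl-2-[(2-iodo-3,5-dimethoxyphenyl)methyl]-1,3-dioxolane
Conditions: NIS, MeCN, 0 °C → rt, dark
Reagents that add atoms: N-iodosuccinimide, O=C1CCC(=O)N1I
Why: Electrophilic aromatic iodination at the carbon ortho to the benzylic CH2, which is para to one methoxy group and ortho to the other (the favoured site for 1-alkyl-3,5-dimethoxybenzenes, and the two such carbons are symmetry-equivalent), under acid-free conditions that should spare the dioxolane.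

**Step 5**
Reactants: 8 orsellinic acid (2,4-dihydroxy-6-methylbenzoic acid)
Product: 9 benzyl orsellinate (benzyl 2,4-dihydroxy-6-methylbenzoate)
Conditions: BnBr, KHCO3, DMF, rt
Reagents that add atoms: benzyl bromide, BrCc1ccccc1
Why: Carboxylate O-alkylation (SN2), since hydrogencarbonate deprotonates only the carboxylic acid and so the phenols should stay free, and room temperature avoids decarboxylation of orsellinic acid.

**Step 6**
Reactants: 7 2-heptyl-2-[(2-iodo-3,5-dimethoxyphenyl)methyl]-1,3-dioxolane; 9 benzyl orsellinate; 10 carbon monoxide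
Product: 11 benzyl 4-({2-[(2-heptyl-1,3-dioxolan-2-yl)methyl]-4,6-dimethoxybenzoyl}oxy)-2-hydroxy-6-methylbenzoate
Conditions: Pd(OAc)2 (5 mol %), Xantphos (6 mol %), Et3N, CO (1 atm), toluene, 90 °C
Reagents that add atoms: none
Why: Pd(OAc)2 is reduced in situ to a zerovalent palladium–Xantphos complex that inserts into the C–I bond of 7; CO then coordinates and migrates into the aryl–palladium bond, which relieves the crowding between the two ortho substituents, and the triethylammonium phenoxide of 9 displaces iodide on the aroyl-palladium so that C–O reductive elimination releases the aryl ester and returns zerovalent palladium. The closest known reaction type is the palladium-catalysed aryloxycarbonylation (Heck-type carbonylation) of aryl iodides with phenols under 1 atm of CO, for which the wide-bite-angle ligand Xantphos is established. No ring is closed and no stereocentre is formed; the two new bonds are ring A C1–C(=O) and C(=O)–O(ring B C4). The step needs O-acylation at the 4-OH of 9 and not at the 2-OH: the 2-OH is held in a hydrogen bond to the benzyl ester carbonyl and is less acidic and more hindered, whereas the 4-OH is the free, more acidic phenol. It also needs the aroyl-palladium to be trapped only intermolecularly, and with the ketone locked as the dioxolane there is no enol or enolate oxygen that could close an isocoumarin. Because the carboxyl carbon arrives as CO, the hindered ring A acid never has to be made or activated.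

**Step 7**
Reactants: 11 benzyl 4-({2-[(2-heptyl-1,3-dioxolan-2-yl)methyl]-4,6-dimethoxybenzoyl}oxy)-2-hydroxy-6-methylbenzoate
Product: 12 benzyl 4-{[2,4-dimethoxy-6-(2-oxononyl)benzoyl]oxy}-2-hydroxy-6-methylbenzoate
Conditions: 2 M HCl, THF, rt
Reagents that add atoms: water, O
Why: Acid-catalysed ketal hydrolysis, to which the di-ortho-substituted aryl ester and the benzyl ester should be stable at room temperature; the dioxolane is removed here, before the Lewis acid step, because BCl3 would otherwise open it in an uncontrolled way.

**Step 8**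
Reactants: 12 benzyl 4-{[2,4-dimethoxy-6-(2-oxononyl)benzoyl]oxy}-2-hydroxy-6-methylbenzoate
Product: 13 benzyl 2-hydroxy-4-{[2-hydroxy-4-methoxy-6-(2-oxononyl)benzoyl]oxy}-6-methylbenzoate
Conditions: BCl3 (3 equiv), CH2Cl2, −78 → −20 °C; then H2O
Reagents that add atoms: none
Why: Chelation-controlled ether cleavage, in which boron bridges the depside carbonyl and the neighbouring ring A methoxy oxygen and chloride removes that methyl group as chloromethane, while the unchelated 4-methoxy group should survive at low temperature; any benzyl ester lost here would already be the target acid.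

**Step 9**
Reactants: 13 benzyl 2-hydroxy-4-{[2-hydroxy-4-methoxy-6-(2-oxononyl)benzoyl]oxy}-6-methylbenzoate
Product: 14 2-hydroxy-4-{[2-hydroxy-4-methoxy-6-(2-oxononyl)benzoyl]oxy}-6-methylbenzoic acid (CNP0320117.0)
Conditions: H2 (1 atm), Pd/C (10 wt %), EtOAc, rt
Reagents that add atoms: none
Why: Hydrogenolysis of the benzyl ester under neutral conditions, which should leave the aliphatic ketone, the aryl ester and the methyl ether untouched and exposes the acid without any acid or base that could trigger decarboxylation or cyclisation.

**Compound list**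
1 | 3,5-dimethoxyphenylacetic acid | COc1cc(CC(=O)O)cc(OC)c1 | starting material
2 | 2-(3,5-dimethoxyphenyl)-1-(1H-imidazol-1-yl)ethan-1-one (acyl imidazolide, not isolated) | COc1cc(CC(=O)n2ccnc2)cc(OC)c1 | intermediate
3 | 2-(3,5-dimethoxyphenyl)-N-methoxy-N-methylacetamide | COc1cc(CC(=O)N(C)OC)cc(OC)c1 | intermediate
4 | heptylmagnesium bromide | CCCCCCC[Mg]Br | starting material
5 | 1-(3,5-dimethoxyphenyl)nonan-2-one | CCCCCCCC(=O)Cc1cc(OC)cc(OC)c1 | intermediate
6 | 2-[(3,5-dimethoxyphenyl)methyl]-2-heptyl-1,3-dioxolane | CCCCCCCC1(Cc2cc(OC)cc(OC)c2)OCCO1 | intermediate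
7 | 2-heptyl-2-[(2-iodo-3,5-dimethoxyphenyl)methyl]-1,3-dioxolane | CCCCCCCC1(Cc2cc(OC)cc(OC)c2I)OCCO1 | intermediate
8 | orsellinic acid (2,4-dihydroxy-6-methylbenzoic acid) | Cc1cc(O)cc(O)c1C(=O)O | starting material
9 | benzyl orsellinate (benzyl 2,4-dihydroxy-6-methylbenzoate) | Cc1cc(O)cc(O)c1C(=O)OCc1ccccc1 | intermediate
10 | carbon monoxide | [C-]#[O+] | starting material
11 | benzyl 4-({2-[(2-heptyl-1,3-dioxolan-2-yl)methyl]-4,6-dimethoxybenzoyl}oxy)-2-hydroxy-6-methylbenzoate | CCCCCCCC1(Cc2cc(OC)cc(OC)c2C(=O)Oc2cc(C)c(C(=O)OCc3ccccc3)c(O)c2)OCCO1 | intermediate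
12 | benzyl 4-{[2,4-dimethoxy-6-(2-oxononyl)benzoyl]oxy}-2-hydroxy-6-methylbenzoate | CCCCCCCC(=O)Cc1cc(OC)cc(OC)c1C(=O)Oc1cc(C)c(C(=O)OCc2ccccc2)c(O)c1 | intermediate
13 | benzyl 2-hydroxy-4-{[2-hydroxy-4-methoxy-6-(2-oxononyl)benzoyl]oxy}-6-methylbenzoate | CCCCCCCC(=O)Cc1cc(OC)cc(O)c1C(=O)Oc1cc(C)c(C(=O)OCc2ccccc2)c(O)c1 | intermediate
14 | 2-hydroxy-4-{[2-hydroxy-4-methoxy-6-(2-oxononyl)benzoyl]oxy}-6-methylbenzoic acid | CCCCCCCC(=O)Cc1cc(OC)cc(O)c1C(=O)Oc1cc(C)c(C(=O)O)c(O)c1 | target

**Step count.** Total: 9 steps. Longest linear sequence: 8 steps (steps 1, 2, 3, 4, 6, 7, 8, 9, from 1 to 14); step 5 is a one-step branch to 9.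

**Steps most likely to fail**

1. Step 6. Oxidative addition at the electron-rich, doubly ortho-substituted C–I bond may be slow enough for hydrodeiodination to compete, or the crowded aroyl-palladium may be captured too slowly by the weakly nucleophilic phenoxide. Fallback, from 7 back to 11: iodine–lithium exchange on 7 (n-BuLi, THF, −78 °C) should give {2-[(2-heptyl-1,3-dioxolan-2-yl)methyl]-4,6-dimethoxyphenyl}lithium F1. Quenching with CO2 and cold acidification with dilute HCl to pH 4 should give 2-[(2-heptyl-1,3-dioxolan-2-yl)methyl]-4,6-dimethoxybenzoic acid F2, which cannot lactonise because its ketone is still a ketal. A carbodiimide esterification of this acid with the 4-OH of 9 (DCC, catalytic DMAP, CH2Cl2, 0 °C → rt) should then give 11.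

2. Step 8. BCl3 may cleave the boron-chelated benzyl ester of ring B and transfer the benzyl cation onto the electron-rich rings. A lesser concern, limited by low temperature and short contact time, is attack of the side-chain carbonyl on the boron-activated depside carbonyl. Fallback, from 12 back to 14: hydrogenolyse first (H2, Pd/C, EtOAc, rt) to 4-{[2,4-dimethoxy-6-(2-oxononyl)benzoyl]oxy}-2-hydroxy-6-methylbenzoic acid F3. Then apply BCl3 in CH2Cl2 at −78 → −20 °C to this benzyl-free acid, so that the chelation-directed demethylation should lead directly to 14.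

3. Step 4. Traces of acid formed during iodination may open the dioxolane, and under acid-free conditions the iodination may be slow, with attack at the carbon between the two methoxy groups if it is forced. Fallback, from 5 back to 7: iodinate the ketone itself, where acid activation of the iodinating agent is allowed (NIS, catalytic CF3CO2H, MeCN, 0 °C), to give 1-(2-iodo-3,5-dimethoxyphenyl)nonan-2-one F4. Ketalise this iodoketone with ethylene glycol under the conditions of step 3 to reach 7.

**Further compounds**
F1 | step 6 | {2-[(2-heptyl-1,3-dioxolan-2-yl)methyl]-4,6-dimethoxyphenyl}lithium | CCCCCCCC1(Cc2cc(OC)cc(OC)c2[Li])OCCO1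
F2 | step 6 | 2-[(2-heptyl-1,3-dioxolan-2-yl)methyl]-4,6-dimethoxybenzoic acid | CCCCCCCC1(Cc2cc(OC)cc(OC)c2C(=O)O)OCCO1
F3 | step 8 | 4-{[2,4-dimethoxy-6-(2-oxononyl)benzoyl]oxy}-2-hydroxy-6-methylbenzoic acid | CCCCCCCC(=O)Cc1cc(OC)cc(OC)c1C(=O)Oc1cc(C)c(C(=O)O)c(O)c1
F4 | step 4 | 1-(2-iodo-3,5-dimethoxyphenyl)nonan-2-one | CCCCCCCC(=O)Cc1cc(OC)cc(OC)c1I
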